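Slowness is what I look for first, and Thursday's flask shows none late on: its target reads 39.7% at 1.33 min and 40.0% at 8.00 min, a difference smaller than the scatter of 0.5 percentage points. Thursday's run is the flask asked about, followed so far.

in all of them: starting material 0.099 M; gas 49 mM (held)

|  | fresh partner | temperature | remark | time |
|---|---|---|---|---|
| Thursday's | 0.094 M | 25 °C | the very flask that is asked about, followed so far |  |
| Friday's | 0.063 M | 20 °C | run made earlier |  |
| flask | 0.0940 M | 25 °C |  | 12 min |

Thursday's run (percent of the starting material charged)

| time / min | target / % |
|---|---|
| 0.500 | 30.2 |
| 1.33 | 39.7 |
| 3.00 | 40.2 |
| 8.00 | 40.0 |

Friday's run (percent of the starting material charged)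

| time / s | target / % |
|---|---|
| 25.0 | 13.5 |
| 50.0 | 24.5 |
| 80.0 | 28.0 |
| 120 | 30.8 |

(scatter of a reading: 0.5 percentage points)

1. target, in percent of the starting material first charged, at 12 min
2. what to do for the largest gain in target; "none" if nothing gains more than 2 percentage points (ochre / green / grey / red / none)
3. target present, with what was taken out counted in, in percent of the starting material first charged, after grey
4. target present, with what was taken out counted in, in percent of the starting material first charged, after red

- ochre: at 12 min raise the temperature by 25 K, then wait 4.0 min
- green: at 12 min add fresh partner, 100% of the amount charged, then wait 4.0 min
- grey: change nothing and wait 4.0 min more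
- red: at 12 min take out 90% of the target then present, then wait 4.0 min

- at the start none of coupling partner is dissolved
- what is taken out of target is counted as made
- what may be going on: starting material + coupling partner -> open intermediate; coupling partner + fresh partner -> second intermediate; open intermediate + second intermediate -> target; gas <-> coupling partner; second intermediate -> side product
- additions bring no volume worth counting

So I follow one molecule of fresh partner. It becomes second intermediate, and there the road forks: target if it meets open intermediate, side product if it does not. In Thursday's flask, the last reading of 40.0% of 0.099 M starting material is 0.0396 M of target from 0.094 M fresh partner, so by that reading 42.1% of the fresh partner charged ends in target; that is the capture share. Friday's run, colder, with less fresh partner and still rising, gives 48.4% at its last reading, but two settings differ there, so I lean on Thursday's flask. Its target stays near 40.0% of the starting material charged, less than that charge allows, so I take fresh partner as the limiting reagent.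

The asked flask has Thursday's charges and temperature, so I commit to 40.0% at 12 min. Grey, red and ochre bring no fresh partner, so I expect them to add no target. Green is the one to reckon, and its weak link is the share itself, since the fork's odds should follow open intermediate. The odds on Thursday are 0.728, with open intermediate averaging perhaps 80.0% of the charge if it forms quickly. A second charge starts from 60.0%, so its odds are 0.546, its share 35.3%, and green should gain about 34 points, more than the 2 points needed.

The forecast gives 40% now, 40% after grey, 40% after red and green as best, saying “Only adding fresh partner restarts production”.

The flask gives 39.7% at 12 min, with 0% of its fresh partner free, 39.7% after grey, 39.7% after red, and green as best, gaining 33 points.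

    starting material + coupling partner → open intermediate (k = 2.10 M⁻¹ s⁻¹, Ea = 48.0 kJ mol⁻¹)
    coupling partner + fresh partner → second intermediate (k = 1.30 M⁻¹ s⁻¹, Ea = 56.0 kJ mol⁻¹)
    open intermediate + second intermediate → target (k = 1.60 M⁻¹ s⁻¹, Ea = 61.0 kJ mol⁻¹)
    gas ⇌ coupling partner, rate k4*(csat - [coupling partner]) (kL = 1.90 s⁻¹)
    second intermediate → side product (k = 0.120 s⁻¹, Ea = 80.0 kJ mol⁻¹)
    (constants at 25 °C)

With open intermediate at 60.3% of the charge at 12 min, second intermediate made under green enters target at first at 0.0954 s⁻¹, slower than the 0.12 s⁻¹ at which it enters side product. Green's capture on its added charge comes to 35.3%. In the neighbouring flask with 0.056 M of fresh partner, Thursday's capture share gives 23.8% of target, and that flask holds 25.2%.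

Readings and results are simulated for an exercise; the scatter is artificial.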